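## The problem

Numbering used throughout: macrolide ring O1, C2 (methyl carbinol), C3, C4, C5 (ketone), C6, C7, C8, C9, C10 (ester carbonyl); γ-lactone C8–O11–C12(=O)–C13–C7; furan O1′, C2′–C5′ (C2′ on C13); side chain C1″–C4″ (C3″ is the carbinol).

Cordycicadin B (37) is a ten-membered keto-lactone cis-fused through C7–C8 to a γ-butyrolactone whose α-carbon C13 carries a 2,5-disubstituted furan ending in an (R)-3-hydroxybutyl chain. Of its five stereocentres, C2 (R) and C3″ (R) are isolated methyl carbinols that can be bought, whereas C7, C8 and C13 (all S) form a contiguous all-cis triad on the five-membered ring. C8 can direct C7, because hydrogen adds to a C7=C13 butenolide from the face away from the C9 chain. The finished cis-bicycle can direct C13, but the furyl group must end on the concave face, cis to C6, and C13–H is acidic, so this centre has to be set late and kinetically. The fragile groups are the electron-rich 2,5-dialkylfuran (acid, oxidants, hydrogenation), the β-acyloxy ester C10–C9–C8–O11 (deprotonation at C9 opens the γ-lactone by E1cB), and the C5 ketone (it would enolise in competition and would trap the C2 hydroxyl of a seco acid as a five-membered hemiketal). The ten-membered ring has to be closed without the help of a double bond. The key step is possible because the furan is bound through C2′ to the one readily enolised carbon of the bicycle: C13–C2′ is an aldol bond, C2′–C3′–C4′ is an acrolein unit, and C5′ with C1″–C4″ is a terminal alkynol. The bonds C4′–C5′ and O1′–C5′ can therefore be made on the finished bicycle from a (Z)-iodoallylic alcohol, and aromatisation erases the C2′ carbinol centre.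

## Retrosynthesis

**End game, C13–H.** 37 is traced to 36 by removing two protecting groups that fall in one mild aqueous acid treatment: the C5 dioxolane and the C3″ triethylsilyl ether. 36 is the kinetic protonation product of enolate 35, which comes from the C13 epimer 34. Any carbon substituent introduced at C13 of the cis-fused bicycle lands on the convex face, so the C13–H bond is the one formed last: the proton is then delivered from that face and pushes the furyl group to the concave side. The forward step needs a base that touches only C13–H (an α-heteroaryl lactone, far more acidic than C9–H) and an irreversible quench.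

**Furan, C4′–C5′ and O1′–C5′ (key disconnection).** In 34 the furan is cut at C4′–C5′ and O1′–C5′, giving the (Z)-iodoallylic alcohol 29 and the silylated alkynol 31 (from 30). The neighbouring cuts are C13–C2′ with a preformed furan, or closure of a 1,4-diketone. Against them, this cut keeps the sensitive furan out of every earlier step, needs only an sp2–sp coupling that tolerates a free hydroxyl and both lactones, and buys the C3″ centre with the alkyne. It removes five carbons, the aromatic ring and one stereocentre, and makes no demand on the C2′ configuration of 29. The forward reaction must retain the (Z) geometry and let only the C2′ hydroxyl reach the alkyne; the silyl ether in 31 provides the second point.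

**Side-chain anchor, C13–C2′.** 29 is cut at C13–C2′ into the lithium enolate 28 of the bicyclic lactone 23 and (Z)-3-iodoacrolein 27, which comes from 25 and ultimately 24. Attaching this unit before ring closure would put a second hydroxyl into the lactonisation and carry a vinyl iodide through several steps. At the bicycle the aldol needs only enolisation at C13 rather than C9. The γ-lactone has the s-cis ester geometry and is the more acidic site. Neither new centre needs control.

**Ten-membered ring, O1–C10.** 23 is opened at the ester bond to the seco acid 21. Compared with C–C closures at C3–C4 or C8–C9, this cut lets the two halves be joined earlier by a chemoselective ketone synthesis, and the cis-γ-lactone holds C6 and C9 on one face as a turn. 21 is monocyclic with all three of its stereocentres fixed. The forward reaction is a medium-ring lactonisation at high dilution, with C5 masked as the dioxolane so that the C2 hydroxyl stays free.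

**Chain junction, C4–C5.** 21 comes from 19 by saponification (via the ring-opened salt 20) and 19 from ketone 18 by ketalisation. 18 is cut at C4–C5 into the acid chloride 16 of acid 12 and the alkylzinc iodide 17, made from iodide 15, which comes from 13 through 14. The cut falls at a ketone, the one bond of the chain that can be formed in the presence of the γ-lactone and the methyl ester, and it separates the bought C2 centre from the lactone half. The acetate on C2 tolerates the zinc reagent and leaves in the same saponification as the methyl ester.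

**C7 and C6–C7.** 12 comes from the tert-butyl ester 11, and 11 from butenolide 10 by hydrogenation, which sets C7 from C8. Conjugate addition to a butenolide lacking the C7 substituent would give the trans-lactone instead. 10 is cut at C6–C7 into vinyl triflate 7 and the Reformatsky reagent 9 (from 8). The coupling is neutral, so C8 is not at risk, and it delivers C5 as an ester distinguishable from the C10 methyl ester.

**Tetronic acid from malate.** 7 is the triflate of tetronic acid 6, which comes from 4 by hydrogenolysis and decarboxylation (via 5). 4 is the Dieckmann product of the mixed malonate 3, made from dimethyl (S)-malate 1 and mono-benzyl malonate 2. Malate C2 becomes C8, C1 becomes C7, C3–C4 become C9–C10, and the malonate supplies C12 and C13. A Claisen closure of an O-acetyl malate would need an unstabilised enolate beside a β-acyloxy ester and would eliminate. The malonate anion is stabilised and closes onto the α-oxygenated ester without that risk.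

## Roads not taken

Alternative 1: The ten-membered ring is cut at C3–C4 instead of O1–C10. A diene A1, with a vinyl ketone at C5 and the C10 acid esterified by a butenyl alcohol, would be closed by a ruthenium alkylidene (second-generation Grubbs-type catalyst) to the enone A2, and the C3=C4 bond then reduced.
- Merits: the ester bond is made intermolecularly, ring closure by alkene formation is the best-precedented entry to ten-membered lactones and cannot trigger E1cB at C9, and no ketal is needed.
- Weak points: both alkenes are poor partners (an electron-poor vinyl ketone and an alkene on an oxygen-bearing secondary carbon), so the closure would be slow and dilute. The vinyl ketone beside the activated C6 methylene is prone to polymerise or isomerise. A1 already contains the furan and the cis C13 centre, so both must survive metathesis and an enone reduction that has to spare the furan. C13 would be set on a monocyclic lactone with less facial bias.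
- Comparison: in reliability of ring closure this road is probably better than lactonisation of 21. The chosen plan sets against that a furan and a labile C13 centre that exist only in the last three steps, and C13 control by the complete bicycle. Step counts are similar.

Alternative 2: C13–C7 and C5–C6 are cut together. An eleven-membered β-keto bis-lactone A3, with C5 and C12 flanking C13 and a vinyl group on C8, would be irradiated. The C5=C13 enol adds across the vinyl group, and retro-aldol opening of the cyclobutanol (de Mayo sequence) contracts the ring to the silyl ether A4.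
- Merits: two C–C bonds, the ring fusion and two stereocentres in one operation, from a precursor assembled by esterifications. If it worked it would be clearly shorter than the chosen plan.
- Weak points: the de Mayo reaction is dependable for β-diketones, less so for an α-heteroaryl β-keto ester. The furan is itself photoactive. Regiochemistry and facial selectivity relative to C8 rest on the unknown conformation of an eleven-membered ring. C13 emerges from a retro-aldol and need not come out cis. A3 itself needs a macrolactonisation.
- Comparison: the chosen plan is longer, but uses only precedented reaction types and takes C7 from C8 by hydrogenation rather than from an untested transannular photoreaction.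

Alternative 3: The ring is cut at C8–C9. An aldehyde A5, carrying a bromoacetate on O1 with C7 and C13 already set and C12 as methyl ester, would be treated with SmI2. The samarium enolate adds to the C8 aldehyde to give the ten-membered β-hydroxy lactone A6, which then lactonises onto C12.
- Merits: SmI2 Reformatsky closures are among the best routes to medium-ring lactones, since trivalent samarium templates the ring and high dilution is not needed. The ester is again made intermolecularly.
- Weak points: C8 is created in the ring closure, and its configuration relative to C7 depends on the facial preference of an α-branched aldehyde in a macrocyclic transition state. The wrong epimer leads to a trans-fused lactone. The aldehyde is epimerisable at C7 and C13 is an acidic α-furyl ester centre, so the C7/C13 pair would have to be set in an open chain and carried, with the furan, through many steps.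
- Comparison: the ring closure is probably more dependable than that of 21. The chosen plan sets against it that C8 is bought with 1, C7 follows from it, and C13 is set last.

Key step: step 18

## Route

Assumption: 29 is carried forward as the mixture of its C2′ carbinol epimers (and of any C13 epimer), because step 18 destroys the first centre and step 19 resets the second.

Step 1
Reactants: 1 dimethyl (S)-malate; 2 mono-benzyl malonate
Product: 3 dimethyl (2S)-2-{[3-(benzyloxy)-3-oxopropanoyl]oxy}butanedioate
Conditions: DCC, DMAP (cat.), CH2Cl2, 0 °C → rt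
Reagents that add atoms: none
Why: Steglich esterification of the secondary hydroxyl; the stereocentre (later C8) is not involved.

Step 2
Reactants: 3 dimethyl (2S)-2-{[3-(benzyloxy)-3-oxopropanoyl]oxy}butanedioate
Product: 4 benzyl (5S)-4-hydroxy-5-(2-methoxy-2-oxoethyl)-2-oxo-2,5-dihydrofuran-3-carboxylate
Conditions: KOt-Bu (1.0 equiv), t-BuOH/THF, 0 °C → rt; then 1 M HCl
Reagents that add atoms: none
Why: Dieckmann cyclisation; the stabilised malonate anion attacks the more electrophilic α-oxygenated ester in a five-membered closure and is too weak a base to cause β-elimination of the acyloxy group.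

Step 3
Reactants: 4 benzyl (5S)-4-hydroxy-5-(2-methoxy-2-oxoethyl)-2-oxo-2,5-dihydrofuran-3-carboxylate
Product: 6 methyl 2-[(2S)-3-hydroxy-5-oxo-2,5-dihydrofuran-2-yl]acetate, via 3-carboxytetronic acid 5 (not isolated)
Conditions: H2 (1 atm), 10% Pd/C, EtOAc, rt; then 50 °C
Reagents that add atoms: none
Why: Hydrogenolysis of the benzyl ester gives a vinylogous β-keto acid that should decarboxylate on gentle warming; the enolised tetronic acid double bond is not reduced under these conditions.

Step 4
Reactants: 6 methyl 2-[(2S)-3-hydroxy-5-oxo-2,5-dihydrofuran-2-yl]acetate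
Product: 7 methyl 2-[(2S)-5-oxo-3-(trifluoromethylsulfonyloxy)-2,5-dihydrofuran-2-yl]acetate
Conditions: Tf2O, i-Pr2NEt, CH2Cl2, −78 °C
Reagents that add atoms: trifluoromethanesulfonic anhydride, O=S(=O)(OS(=O)(=O)C(F)(F)F)C(F)(F)F
Why: O-sulfonylation of the acidic enol of a tetronic acid; the hindered base and low temperature should leave the C8–H and C9–H protons alone.

Step 5
Reactants: 7 methyl 2-[(2S)-5-oxo-3-(trifluoromethylsulfonyloxy)-2,5-dihydrofuran-2-yl]acetate; 8 tert-butyl bromoacetate
Product: 10 tert-butyl 2-[(2S)-2-(2-methoxy-2-oxoethyl)-5-oxo-2,5-dihydrofuran-3-yl]acetate, via Reformatsky reagent 9 (not isolated)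
Conditions: 8, Zn dust (Me3SiCl-activated), THF, 40 °C; then 7, Pd(PPh3)4 (5 mol %), THF, rt → 50 °C
Reagents that add atoms: none
Why: Negishi-type cross-coupling of a zinc ester enolate with a vinyl triflate (oxidative addition of the β-triflyloxy enoate to zerovalent palladium, transmetallation, reductive elimination) forms C6–C7 under neutral conditions that should not racemise C8.

Step 6
Reactants: 10 tert-butyl 2-[(2S)-2-(2-methoxy-2-oxoethyl)-5-oxo-2,5-dihydrofuran-3-yl]acetate
Product: 11 tert-butyl 2-[(2S,3R)-2-(2-methoxy-2-oxoethyl)-5-oxooxolan-3-yl]acetate (2,3-cis)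
Conditions: H2 (3 atm), 5% Rh/Al2O3, EtOAc, rt
Reagents that add atoms: none
Why: Heterogeneous syn-hydrogenation of a butenolide; hydrogen is delivered to the face away from the C9 chain on C8, so C7–H and C8–H become cis, and rhodium limits allylic C8–O hydrogenolysis and double-bond migration.

Step 7
Reactants: 11 tert-butyl 2-[(2S,3R)-2-(2-methoxy-2-oxoethyl)-5-oxooxolan-3-yl]acetate
Product: 12 2-[(2S,3S)-2-(2-methoxy-2-oxoethyl)-5-oxooxolan-3-yl]acetic acid
Conditions: CF3CO2H, CH2Cl2, 0 °C → rt
Reagents that add atoms: none
Why: Acidolysis of the tert-butyl ester by loss of isobutene frees the C5 carboxyl while the methyl ester and the lactone stay intact.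

Step 8
Reactants: 13 (R)-butane-1,3-diol
Product: 14 (R)-4-iodobutan-2-ol
Conditions: I2, PPh3, imidazole, CH2Cl2, 0 °C
Reagents that add atoms: iodine, II
Why: Appel-type iodination, selective for the primary hydroxyl; the carbinol centre (later C2) is not involved.

Step 9
Reactants: 14 (R)-4-iodobutan-2-ol
Product: 15 (R)-4-iodobutan-2-yl acetate
Conditions: Ac2O, Et3N, DMAP (cat.), CH2Cl2, 0 °C
Reagents that add atoms: acetic anhydride, CC(=O)OC(C)=O
Why: Acylation of the secondary alcohol; an acetate is tolerated by alkylzinc halides and is cleaved later together with the methyl ester.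

Step 10
Reactants: 12 2-[(2S,3S)-2-(2-methoxy-2-oxoethyl)-5-oxooxolan-3-yl]acetic acid; 15 (R)-4-iodobutan-2-yl acetate
Product: 18 methyl 2-[(2S,3S)-3-[(5R)-5-acetoxy-2-oxohexyl]-5-oxooxolan-2-yl]acetate, via acid chloride 16 (not isolated), via alkylzinc iodide 17 (not isolated)
Conditions: 12, (COCl)2, DMF (cat.), CH2Cl2, 0 °C → rt, evaporate; 15, Zn dust (BrCH2CH2Br/Me3SiCl-activated), THF, 40 °C; combine, Pd(PPh3)4 (5 mol %), THF, 0 °C → rt
Reagents that add atoms: none
Why: Negishi acylation (palladium-catalysed coupling of an alkylzinc halide with an acid chloride) forms C4–C5 and stops at the ketone; the organozinc does not attack lactone, ester or acetate.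

Step 11
Reactants: 18 methyl 2-[(2S,3S)-3-[(5R)-5-acetoxy-2-oxohexyl]-5-oxooxolan-2-yl]acetate
Product: 19 methyl 2-[(2S,3S)-3-({2-[(3R)-3-acetoxybutyl]-1,3-dioxolan-2-yl}methyl)-5-oxooxolan-2-yl]acetate
Conditions: Me3SiOCH2CH2OSiMe3, Me3SiOTf (5 mol %), CH2Cl2, −78 → −20 °C; pyridine quench
Reagents that add atoms: 1,2-bis(trimethylsilyloxy)ethane, C[Si](C)(C)OCCO[Si](C)(C)C
Why: Noyori ketalisation under aprotic conditions masks the unhindered C5 ketone without transesterifying the three ester groups.

Step 12
Reactants: 19 methyl 2-[(2S,3S)-3-({2-[(3R)-3-acetoxybutyl]-1,3-dioxolan-2-yl}methyl)-5-oxooxolan-2-yl]acetate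
Product: 21 2-[(2S,3S)-3-({2-[(3R)-3-hydroxybutyl]-1,3-dioxolan-2-yl}methyl)-5-oxooxolan-2-yl]acetic acid, via ring-opened dicarboxylate 20 (not isolated)
Conditions: LiOH·H2O (4 equiv), THF/MeOH/H2O, 0 °C → rt; then 1 M HCl to pH 3, 0 °C, EtOAc
Reagents that add atoms: lithium hydroxide, [Li+].[OH-]
Why: Saponification cleaves methyl ester and acetate and opens the γ-lactone; on mild acidification the γ-hydroxy acid should re-close, since only the C8 hydroxyl and the C12 carboxyl form a five-membered ring, and the dioxolane should survive the brief exposure at pH 3.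

Step 13
Reactants: 21 2-[(2S,3S)-3-({2-[(3R)-3-hydroxybutyl]-1,3-dioxolan-2-yl}methyl)-5-oxooxolan-2-yl]acetic acid
Product: 23 (2R,7S,8S)-nor-furyl bicyclic lactone 5-ethylene ketal, via mixed anhydride 22 (not isolated)
Conditions: 2,4,6-Cl3C6H2COCl, Et3N, THF, rt; then slow addition to DMAP, toluene, 80 °C (ca. 1 mM)
Reagents that add atoms: none
Why: Yamaguchi macrolactonisation closes O1–C10; the cis-γ-lactone holds the C6 and C9 arms on one face and acts as a turn, and the ketal keeps the C2 hydroxyl free of hemiketal formation.

Step 14
Reactants: 24 ethyl propiolate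
Product: 25 ethyl (Z)-3-iodoacrylate
Conditions: NaI, AcOH, 70 °C
Reagents that add atoms: sodium iodide, [Na+].[I-]
Why: Conjugate addition of iodide to the ynoate with anti protonation gives the (Z)-β-iodoacrylate.

Step 15
Reactants: 25 ethyl (Z)-3-iodoacrylate
Product: 27 (Z)-3-iodoacrolein, via aluminium hemiacetal 26 (not isolated)
Conditions: i-Bu2AlH (1.05 equiv), CH2Cl2, −78 °C; MeOH, then aqueous potassium sodium tartrate, cold; dried solution used at once
Reagents that add atoms: none
Why: Partial reduction of the ester; the tetrahedral aluminium hemiacetal is stable at −78 °C and collapses to the aldehyde on work-up, and cold, immediate use should keep the (Z) geometry.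

Step 16
Reactants: 23 (2R,7S,8S)-nor-furyl bicyclic lactone 5-ethylene ketal; 27 (Z)-3-iodoacrolein
Product: 29 (2R,7S,8S,13R)-13-[(Z)-1-hydroxy-3-iodoprop-2-en-1-yl] bicyclic lactone 5-ethylene ketal (both C2′ epimers), via lithium enolate 28 (not isolated)
Conditions: LiN(SiMe3)2 (1.05 equiv), THF, −78 °C, 20 min; 27 (2 equiv, CH2Cl2), −78 °C; AcOH/THF quench at −78 °C
Reagents that add atoms: none
Why: Aldol addition of a lactone enolate to an enal (1,2-addition); the γ-lactone, locked in the s-cis ester geometry, is several pK units more acidic than the C9 methylene of the macrolactone, so one equivalent of base should enolise C13; the aldehyde enters C13 on the convex face, anti to C6, and the C2′ centre forms without control because it is erased in step 18.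

Step 17
Reactants: 30 (R)-pent-4-yn-2-ol
Product: 31 triethyl{[(2R)-pent-4-yn-2-yl]oxy}silane
Conditions: Et3SiCl, imidazole, CH2Cl2, 0 °C
Reagents that add atoms: chlorotriethylsilane, CC[Si](Cl)(CC)CC
Why: Silylation of the secondary alcohol; the ether keeps this oxygen from adding to the alkyne in step 18 and from forming an alkoxide in step 19, and it falls with the ketal in step 20.

Step 18
Reactants: 29 (2R,7S,8S,13R)-13-[(Z)-1-hydroxy-3-iodoprop-2-en-1-yl] bicyclic lactone 5-ethylene ketal (both C2′ epimers); 31 triethyl{[(2R)-pent-4-yn-2-yl]oxy}silane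
Product: 34 13-epi-cordycicadin B 5-ethylene ketal 3″-triethylsilyl ether, via (Z)-enynol 32 (not isolated), via alkylidene dihydrofuran 33 (not isolated)
Conditions: PdCl2(PPh3)2 (5 mol %), CuI (10 mol %), Et3N (3 equiv), THF, 0 °C → rt; then K2PdI4 (5 mol %, from PdI2 and KI), DMA, 50 °C, same flask
Reagents that add atoms: none
Why: Sonogashira coupling followed by cycloisomerisation of a (Z)-2-en-4-yn-1-ol, both known reaction types for (Z)-3-iodoallylic alcohols. Zerovalent palladium inserts into the C4′–I bond with retention of the (Z) geometry, the copper acetylide of 31 transmetallates and reductive elimination forms C4′–C5′, giving enynol 32. Divalent palladium iodide (helped by the copper and palladium already present) then activates the alkyne, the C2′ hydroxyl adds anti to the metal in a 5-exo-dig closure that forms O1′–C5′, and protodemetallation gives the (Z)-alkylidene dihydrofuran 33. A 1,3-hydrogen shift from C2′ to the exocyclic carbon, driven by aromatisation, turns 33 into the furan 34, the exocyclic carbon becoming C1″. No stereocentre is created: the C2′ carbinol centre is destroyed, so both aldol epimers converge, and C2, C7, C8, C13 and C3″ are not touched. The step needs hydroxyl and alkyne cis on the double bond, which the geometry of 27 fixes and the coupling retains, and it needs the C2′ hydroxyl to be the only one within reach of the alkyne, which the silyl ether of 31 secures by excluding 5-endo-dig addition of the C3″ oxygen. The neutral, amine-buffered medium should keep the β-hydroxy lactone from retro-aldol cleavage and leave C9–H alone.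

Step 19
Reactants: 34 13-epi-cordycicadin B 5-ethylene ketal 3″-triethylsilyl ether
Product: 36 cordycicadin B 5-ethylene ketal 3″-triethylsilyl ether, via potassium enolate 35 (not isolated)
Conditions: KN(SiMe3)2 (1.1 equiv), THF, −78 °C, 10 min; inverse quench into AcOH (5 equiv)/THF, −78 °C
Reagents that add atoms: none
Why: Deprotonation and kinetic protonation of an α-heteroaryl lactone enolate; only C13–H is acidic enough for the silyl amide, and the proton should be delivered to the planar enolate from the convex face, anti to C6 and C9, placing the furyl group cis to C6 (13S); the cold excess of acid makes the quench irreversible.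

Step 20
Reactants: 36 cordycicadin B 5-ethylene ketal 3″-triethylsilyl ether
Product: 37 cordycicadin B
Conditions: 1 M aq. HCl/THF (1:4), 0 °C → rt
Reagents that add atoms: water, O
Why: Acid hydrolysis of the dioxolane and of the triethylsilyl ether in one operation; acid-catalysed enolisation of a lactone is slow, so C13 should hold, and a 2,5-dialkylfuran tolerates brief dilute acid at room temperature.

## Compound list

1 | dimethyl (S)-malate | COC(=O)C[C@H](O)C(=O)OC | starting material
2 | mono-benzyl malonate (3-(benzyloxy)-3-oxopropanoic acid) | OC(=O)CC(=O)OCc1ccccc1 | starting material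
3 | dimethyl (2S)-2-{[3-(benzyloxy)-3-oxopropanoyl]oxy}butanedioate | COC(=O)C[C@H](OC(=O)CC(=O)OCc1ccccc1)C(=O)OC | intermediate
4 | benzyl (5S)-4-hydroxy-5-(2-methoxy-2-oxoethyl)-2-oxo-2,5-dihydrofuran-3-carboxylate | COC(=O)C[C@@H]1OC(=O)C(C(=O)OCc2ccccc2)=C1O | intermediate
5 | (5S)-4-hydroxy-5-(2-methoxy-2-oxoethyl)-2-oxo-2,5-dihydrofuran-3-carboxylic acid | COC(=O)C[C@@H]1OC(=O)C(C(=O)O)=C1O | intermediate (not isolated)
6 | methyl 2-[(2S)-3-hydroxy-5-oxo-2,5-dihydrofuran-2-yl]acetate | COC(=O)C[C@@H]1OC(=O)C=C1O | intermediate
7 | methyl 2-[(2S)-5-oxo-3-(trifluoromethylsulfonyloxy)-2,5-dihydrofuran-2-yl]acetate | COC(=O)C[C@@H]1OC(=O)C=C1OS(=O)(=O)C(F)(F)F | intermediate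
8 | tert-butyl bromoacetate | CC(C)(C)OC(=O)CBr | starting material
9 | (2-tert-butoxy-2-oxoethyl)zinc bromide | CC(C)(C)OC(=O)C[Zn]Br | intermediate (not isolated)
10 | tert-butyl 2-[(2S)-2-(2-methoxy-2-oxoethyl)-5-oxo-2,5-dihydrofuran-3-yl]acetate | COC(=O)C[C@@H]1OC(=O)C=C1CC(=O)OC(C)(C)C | intermediate
11 | tert-butyl 2-[(2S,3R)-2-(2-methoxy-2-oxoethyl)-5-oxooxolan-3-yl]acetate (2,3-cis) | COC(=O)C[C@@H]1OC(=O)C[C@@H]1CC(=O)OC(C)(C)C | intermediate
12 | 2-[(2S,3S)-2-(2-methoxy-2-oxoethyl)-5-oxooxolan-3-yl]acetic acid (2,3-cis) | COC(=O)C[C@@H]1OC(=O)C[C@@H]1CC(=O)O | intermediate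
13 | (R)-butane-1,3-diol | C[C@@H](O)CCO | starting material
14 | (R)-4-iodobutan-2-ol | C[C@@H](O)CCI | intermediate
15 | (R)-4-iodobutan-2-yl acetate | C[C@@H](OC(C)=O)CCI | intermediate
16 | methyl 2-[(2S,3R)-3-(2-chloro-2-oxoethyl)-5-oxooxolan-2-yl]acetate | COC(=O)C[C@@H]1OC(=O)C[C@@H]1CC(=O)Cl | intermediate (not isolated)
17 | [(3R)-3-acetoxybutyl]zinc iodide | C[C@@H](OC(C)=O)CC[Zn]I | intermediate (not isolated)
18 | methyl 2-[(2S,3S)-3-[(5R)-5-acetoxy-2-oxohexyl]-5-oxooxolan-2-yl]acetate | C[C@@H](OC(C)=O)CCC(=O)C[C@H]1CC(=O)O[C@H]1CC(=O)OC | intermediate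
19 | methyl 2-[(2S,3S)-3-({2-[(3R)-3-acetoxybutyl]-1,3-dioxolan-2-yl}methyl)-5-oxooxolan-2-yl]acetate | C[C@@H](OC(C)=O)CCC1(OCCO1)C[C@H]2CC(=O)O[C@H]2CC(=O)OC | intermediate
20 | dilithium 3-hydroxy-4-{[2-(3-hydroxybutyl)-1,3-dioxolan-2-yl]methyl}hexanedioate (ring-opened form of 21, same configurations) | [Li+].[Li+].C[C@@H](O)CCC1(OCCO1)C[C@@H](CC(=O)[O-])[C@@H](O)CC(=O)[O-] | intermediate (not isolated)
21 | 2-[(2S,3S)-3-({2-[(3R)-3-hydroxybutyl]-1,3-dioxolan-2-yl}methyl)-5-oxooxolan-2-yl]acetic acid (seco acid) | C[C@@H](O)CCC1(OCCO1)C[C@H]2CC(=O)O[C@H]2CC(=O)O | intermediate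
22 | mixed anhydride of 21 with 2,4,6-trichlorobenzoic acid | C[C@@H](O)CCC1(OCCO1)C[C@H]2CC(=O)O[C@H]2CC(=O)OC(=O)c3c(Cl)cc(Cl)cc3Cl | intermediate (not isolated)
23 | (2R,7S,8S)-nor-furyl bicyclic lactone 5-ethylene ketal (ten-membered lactone O1–C10 cis-fused at C7–C8 to the γ-lactone, C13 = CH2) | C[C@@H]1CCC2(OCCO2)C[C@@H]3[C@H](CC(=O)O1)OC(=O)C3 | intermediate
24 | ethyl propiolate | CCOC(=O)C#C | starting material
25 | ethyl (Z)-3-iodoacrylate | CCOC(=O)/C=C\I | intermediate
26 | diisobutylaluminium hemiacetal of 25 | CCOC(O[Al](CC(C)C)CC(C)C)/C=C\I | intermediate (not isolated)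
27 | (Z)-3-iodoacrolein | O=C/C=C\I | intermediate (used as cold solution)
28 | lithium enolate of 23 (C12–C13) | [Li+].C[C@@H]1CCC2(OCCO2)C[C@@H]3[C@H](CC(=O)O1)OC([O-])=C3 | intermediate (not isolated)
29 | (2R,7S,8S,13R)-13-[(Z)-1-hydroxy-3-iodoprop-2-en-1-yl] bicyclic lactone 5-ethylene ketal (both C2′ epimers) | C[C@@H]1CCC2(OCCO2)C[C@@H]3[C@H](CC(=O)O1)OC(=O)[C@H]3C(O)/C=C\I | intermediate
30 | (R)-pent-4-yn-2-ol | C[C@@H](O)CC#C | starting material
31 | triethyl{[(2R)-pent-4-yn-2-yl]oxy}silane | C[C@@H](O[Si](CC)(CC)CC)CC#C | intermediate
32 | (2R,7S,8S,13R)-13-[(2Z,7R)-1-hydroxy-7-(triethylsilyloxy)oct-2-en-4-yn-1-yl] bicyclic lactone 5-ethylene ketal (C2′ epimers) | C[C@@H]1CCC2(OCCO2)C[C@@H]3[C@H](CC(=O)O1)OC(=O)[C@H]3C(O)/C=C\C#CC[C@@H](C)O[Si](CC)(CC)CC | intermediate (not isolated)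
33 | (Z)-2-alkylidene-2,5-dihydrofuran (O1′–C5′ closed, exocyclic C5′=C1″, C2′–H still present) | C[C@@H]1CCC2(OCCO2)C[C@@H]3[C@H](CC(=O)O1)OC(=O)[C@H]3C4C=C/C(=C/C[C@@H](C)O[Si](CC)(CC)CC)O4 | intermediate (not isolated)
34 | 13-epi-cordycicadin B 5-ethylene ketal 3″-triethylsilyl ether (2R,7S,8S,13R,3″R) | C[C@@H]1CCC2(OCCO2)C[C@@H]3[C@H](CC(=O)O1)OC(=O)[C@H]3c1ccc(CC[C@@H](C)O[Si](CC)(CC)CC)o1 | intermediate
35 | potassium enolate of 34 (C12–C13) | [K+].C[C@@H]1CCC2(OCCO2)C[C@@H]3[C@H](CC(=O)O1)OC([O-])=C3c1ccc(CC[C@@H](C)O[Si](CC)(CC)CC)o1 | intermediate (not isolated)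
36 | cordycicadin B 5-ethylene ketal 3″-triethylsilyl ether (2R,7S,8S,13S,3″R) | C[C@@H]1CCC2(OCCO2)C[C@@H]3[C@H](CC(=O)O1)OC(=O)[C@@H]3c1ccc(CC[C@@H](C)O[Si](CC)(CC)CC)o1 | intermediate
37 | cordycicadin B (2R,7S,8S,13S,3″R) | C[C@@H]1CCC(=O)C[C@@H]2[C@H](CC(=O)O1)OC(=O)[C@@H]2c1ccc(CC[C@@H](C)O)o1 | target

## Step count and least certain steps

Total: 20 steps. Longest linear sequence: 15 steps (1–7, 10–13, 16, 18–20) from dimethyl (S)-malate.

**Step 18 (key step).** The coupling may be slow on the hindered, β-hydroxy-substituted vinyl iodide, which would give the amine time to promote retro-aldol cleavage or dehydration. Alkyne homocoupling may compete, and cyclisation of 32 may stall in a medium that contains phosphine and amine. Fallback (from 23, back at 34): the C4′–C5′ bond is made on small molecules instead. Ester 25 is coupled with 31 (PdCl2(PPh3)2, CuI, Et3N) to ethyl (2Z,7R)-7-(triethylsilyloxy)oct-2-en-4-ynoate F1. Reduction with i-Bu2AlH at −78 °C gives, through the aluminium hemiacetal F2, (2Z,7R)-7-(triethylsilyloxy)oct-2-en-4-ynal F3. Aldol addition of enolate 28 (from 23) to F3 gives enynol 32 directly, which is now isolated and cycloisomerised with Ph3PAuNTf2 (2 mol %) in CH2Cl2 through 33 to 34.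

**Step 16 (aldol).** Deprotonation at C9 in competition with C13 would be followed by β-elimination of O11 and loss of the γ-lactone. The C13 enolate may also attack C10 across the ring (Claisen-type closure to a five-membered ketone), and 27 may isomerise to the (E)-aldehyde before it is consumed. Fallback (from 23, back at 29): the free enolate is avoided. Soft enolisation with Me3SiOTf/Et3N (CH2Cl2, 0 °C), which is selective for the s-cis lactone, gives the trimethylsilyl ketene acetal F4. A Mukaiyama aldol addition of F4 to 27 with BF3·OEt2 at −78 °C gives 29.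

**Step 19 (C13 inversion).** Protonation may show poor facial selectivity, or the product may re-equilibrate with unquenched enolate toward the more stable trans arrangement. Fallback (from 34, back at 36): both hydrogens are delivered by syn addition instead. Enolate 35 is trapped with PhSeBr on the convex face to give the α-phenylselanyl lactone F5. Oxidation (H2O2, pyridine, CH2Cl2, 0 °C) gives the selenoxide F6, which eliminates syn toward C7–H to the C7=C13 butenolide F7. Hydrogenation (H2, Pd/C, EtOAc, stopped before the furan is touched) from the face away from C9 sets C7 and C13 together and gives 36.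

**Step 13 (macrolactonisation).** Oligomerisation may compete with closure of the strained ten-membered ring, and the activated acyl group may lose O11 by β-elimination under DMAP. Fallback (from 12 and 14, back at 23): the alcohol is activated instead of the acid, which requires the C2 epimer.
- Mitsunobu inversion of 14 (PPh3, diisopropyl azodicarboxylate, AcOH) gives (S)-4-iodobutan-2-yl acetate F8.
- Zinc insertion gives [(3S)-3-acetoxybutyl]zinc iodide F9, and acylation with acid chloride 16 (from 12) as in step 10 gives the 2-epi ketone F10.
- Ketalisation as in step 11 gives the 2-epi ketal F11, and saponification as in step 12 gives, through the ring-opened salt F12, the (2S)-seco acid F13.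
- Mitsunobu lactonisation of F13 (PPh3, diisopropyl azodicarboxylate, toluene, high dilution) closes O1–C2 by carboxylate displacement with inversion and gives 23.

## Further compounds

F1 | step 18 | ethyl (2Z,7R)-7-(triethylsilyloxy)oct-2-en-4-ynoate | CCOC(=O)/C=C\C#CC[C@@H](C)O[Si](CC)(CC)CC
F2 | step 18 | diisobutylaluminium hemiacetal of F1 (not isolated) | CCOC(O[Al](CC(C)C)CC(C)C)/C=C\C#CC[C@@H](C)O[Si](CC)(CC)CC
F3 | step 18 | (2Z,7R)-7-(triethylsilyloxy)oct-2-en-4-ynal | O=C/C=C\C#CC[C@@H](C)O[Si](CC)(CC)CC
F4 | step 16 | trimethylsilyl ketene acetal of 23 (C12–C13) | C[C@@H]1CCC2(OCCO2)C[C@@H]3[C@H](CC(=O)O1)OC(O[Si](C)(C)C)=C3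
F5 | step 19 | 13-(phenylselanyl) derivative of 34 (selenium on the convex face) | C[C@@H]1CCC2(OCCO2)C[C@@H]3[C@H](CC(=O)O1)OC(=O)[C@]3([Se]c4ccccc4)c1ccc(CC[C@@H](C)O[Si](CC)(CC)CC)o1
F6 | step 19 | selenoxide of F5 (not isolated) | C[C@@H]1CCC2(OCCO2)C[C@@H]3[C@H](CC(=O)O1)OC(=O)[C@]3([Se](=O)c4ccccc4)c1ccc(CC[C@@H](C)O[Si](CC)(CC)CC)o1
F7 | step 19 | 7,13-didehydro derivative of 36 (C7=C13 butenolide) | C[C@@H]1CCC2(OCCO2)CC3=C(c4ccc(CC[C@@H](C)O[Si](CC)(CC)CC)o4)C(=O)O[C@H]3CC(=O)O1
F8 | step 13 | (S)-4-iodobutan-2-yl acetate | C[C@H](OC(C)=O)CCI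
F9 | step 13 | [(3S)-3-acetoxybutyl]zinc iodide (not isolated) | C[C@H](OC(C)=O)CC[Zn]I
F10 | step 13 | methyl 2-[(2S,3S)-3-[(5S)-5-acetoxy-2-oxohexyl]-5-oxooxolan-2-yl]acetate | C[C@H](OC(C)=O)CCC(=O)C[C@H]1CC(=O)O[C@H]1CC(=O)OC
F11 | step 13 | methyl 2-[(2S,3S)-3-({2-[(3S)-3-acetoxybutyl]-1,3-dioxolan-2-yl}methyl)-5-oxooxolan-2-yl]acetate | C[C@H](OC(C)=O)CCC1(OCCO1)C[C@H]2CC(=O)O[C@H]2CC(=O)OC
F12 | step 13 | dilithium salt of the ring-opened form of F13 (not isolated) | [Li+].[Li+].C[C@H](O)CCC1(OCCO1)C[C@@H](CC(=O)[O-])[C@@H](O)CC(=O)[O-]
F13 | step 13 | 2-[(2S,3S)-3-({2-[(3S)-3-hydroxybutyl]-1,3-dioxolan-2-yl}methyl)-5-oxooxolan-2-yl]acetic acid | C[C@H](O)CCC1(OCCO1)C[C@H]2CC(=O)O[C@H]2CC(=O)O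
A1 | alternative 1 | metathesis precursor: C5 vinyl ketone and C10 (R)-but-3-en-2-yl ester on the furyl cis-lactone (silyl ether) | C[C@@H](OC(=O)C[C@@H]1OC(=O)[C@H](c2ccc(CC[C@@H](C)O[Si](C)(C)C(C)(C)C)o2)[C@@H]1CC(=O)C=C)C=C
A2 | alternative 1 | 3,4-didehydro macrolide tert-butyldimethylsilyl ether (either alkene geometry) | C[C@@H]1C=CC(=O)C[C@@H]2[C@H](CC(=O)O1)OC(=O)[C@@H]2c1ccc(CC[C@@H](C)O[Si](C)(C)C(C)(C)C)o1
A3 | alternative 2 | eleven-membered β-keto bis-lactone with a vinyl group on C8 (C13 epimers) | C[C@@H]1CCC(=O)C(c2ccc(CC[C@@H](C)O[Si](C)(C)C(C)(C)C)o2)C(=O)O[C@H](C=C)CC(=O)O1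
A4 | alternative 2 | cordycicadin B tert-butyldimethylsilyl ether | C[C@@H]1CCC(=O)C[C@@H]2[C@H](CC(=O)O1)OC(=O)[C@@H]2c1ccc(CC[C@@H](C)O[Si](C)(C)C(C)(C)C)o1
A5 | alternative 3 | bromoacetate aldehyde (C8 aldehyde, C12 methyl ester, C5 dioxolane) | C[C@@H](OC(=O)CBr)CCC1(OCCO1)C[C@H](C=O)[C@H](C(=O)OC)c1ccc(CC[C@@H](C)O[Si](C)(C)C(C)(C)C)o1
A6 | alternative 3 | 8-hydroxy macrolactone methyl ester (C5 dioxolane) | C[C@@H]1CCC2(OCCO2)C[C@H]([C@@H](O)CC(=O)O1)[C@H](C(=O)OC)c1ccc(CC[C@@H](C)O[Si](C)(C)C(C)(C)C)o1
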